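## Retrosynthetic overview

1. Feature: the six-membered carbocycle C(CH3)2–CH(CH2O)–C(OH)–C(CH3)(O)–C(=O)–C(CH3) is spanned between its two bridgeheads, C(OH) and C(CH3), by the C5=C6 double bond of the 2-phenyl-2,3-dihydropyran-4-one. This third bridge of the bicyclo[2.2.2]octene stands for an alkyne that has added across a cyclohexa-1,3-diene.
2. Disconnections, backwards: the tetrahydrofuran O–C(CH3) bond (oxidative etherification of a silyl enol ether by the CH2OH arm). Then the pyranone O–C6 bond (benzylic OH displaces a vinyl bromide). Then both bridgehead–alkene bonds, by an intermolecular Diels–Alder reaction of diene 11 with bromo-ynone 18.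
3. Diene 11 comes from 2-methyldimedone, and both C–C bonds are made at the alpha' carbon of a vinylogous ester. The arm goes in first (asymmetric hydroxymethylation). A di-tert-butylsilylene then ties it to the neighbouring enol oxygen, which moves the ketone to the far side for methylation and kinetic silylation.
4. Bromo-ynone 18 comes from ethyl (R)-3-hydroxy-3-phenylpropanoate by Weinreb amide formation, silylation, ethynylation and bromination. The phenyl-bearing centre is bought.
5. Ring order: carbocycle (bought), bicyclo[2.2.2]octadiene (step 12), dihydropyranone (step 14), tetrahydrofuran (step 16).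

Key step: step 12

Assumption: the (S,S)-bipyridine ligand of step 3 is taken to deliver the (R)-alcohol 5. If the sense of induction is the opposite, the (R,R)-ligand is used with no other change.

## Route

Step 1
Reactants: 1 2-methyldimedone
Product: 2 3-(benzyloxy)-2,5,5-trimethylcyclohex-2-en-1-one
Conditions: BnOH (1.5 equiv), p-TsOH·H2O (5 mol %), toluene, reflux, Dean–Stark trap
Reagents that add atoms: benzyl alcohol OCc1ccccc1
Why: Acid-catalysed enol etherification of a cyclic 1,3-dione with azeotropic removal of water; the dione is symmetric, so only one vinylogous ester can form, and benzyl is chosen because it can later be removed without acid or base.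

Step 2
Reactants: 2 3-(benzyloxy)-2,5,5-trimethylcyclohex-2-en-1-one
Product: 4 1-(benzyloxy)-2,5,5-trimethyl-3-(trimethylsilyloxy)cyclohexa-1,3-diene, via lithium enolate 3 (not isolated)
Conditions: LiN(iPr)2 (1.1 equiv), THF, −78 °C; Me3SiCl, −78 to 0 °C; non-aqueous work-up (pentane, filtration)
Reagents that add atoms: chlorotrimethylsilane C[Si](C)(C)Cl
Why: Kinetic alpha'-deprotonation of a vinylogous ester (Stork–Danheiser regiochemistry) followed by O-silylation should give the cross-conjugated silyl dienol ether, the gamma CH2 next to the benzyloxy carbon being left untouched.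

Step 3
Reactants: 4 1-(benzyloxy)-2,5,5-trimethyl-3-(trimethylsilyloxy)cyclohexa-1,3-diene
Product: 5 (6R)-3-(benzyloxy)-6-(hydroxymethyl)-2,5,5-trimethylcyclohex-2-en-1-one
Conditions: aq. HCHO (5 equiv), Sc(OTf)3 (10 mol %), (S,S)-6,6'-bis(1-hydroxy-2,2-dimethylpropyl)-2,2'-bipyridine (12 mol %), DME/H2O 9:1, −20 °C
Reagents that add atoms: formaldehyde C=O
Why: Catalytic asymmetric Mukaiyama aldol reaction (hydroxymethylation of a silicon enolate with aqueous formaldehyde) at the silyl enol ether terminus; the chiral scandium–bipyridine complex binds formaldehyde and selects one face of the planar enol carbon, which sets the ring CH centre as (R).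

Step 4
Reactants: 5 (6R)-3-(benzyloxy)-6-(hydroxymethyl)-2,5,5-trimethylcyclohex-2-en-1-one
Product: 6 (4R)-4-(hydroxymethyl)-2,5,5-trimethylcyclohexane-1,3-dione
Conditions: H2 (1 atm), 10 % Pd/C, EtOAc, rt
Reagents that add atoms: none
Why: Hydrogenolysis of a benzyl vinylogous ester runs like that of a benzyl ester and is neutral, so the beta-hydroxy ketone should lose neither formaldehyde (retro-aldol) nor water and the alpha centre should not epimerise.

Step 5
Reactants: 6 (4R)-4-(hydroxymethyl)-2,5,5-trimethylcyclohexane-1,3-dione
Product: 7 silylene enone (4aR)-2,2-di-tert-butyl-5,5,8-trimethyl-4,4a,5,6-tetrahydro-7H-benzo[d][1,3,2]dioxasilin-7-one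
Conditions: tBu2Si(OTf)2 (1.05 equiv), 2,6-lutidine (2.5 equiv), CH2Cl2, 0 °C
Reagents that add atoms: di-tert-butylsilyl bis(trifluoromethanesulfonate) CC(C)(C)[Si](OS(=O)(=O)C(F)(F)F)(OS(=O)(=O)C(F)(F)F)C(C)(C)C
Why: Cyclic silylene protection with a bis(triflate): once the primary alcohol is silylated only the neighbouring enol oxygen can close a six-membered O–Si–O ring, so the tether fixes the enol ether next to the arm and leaves the far carbonyl as the ketone, a regiochemistry that gamma-deprotonation of a vinylogous ester or O-alkylation of the free dione would not secure.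

Step 6
Reactants: 7 silylene enone
Product: 9 6-methyl silylene enone (4aR)-2,2-di-tert-butyl-5,5,6,8-tetramethyl-4,4a,5,6-tetrahydro-7H-benzo[d][1,3,2]dioxasilin-7-one (both epimers at C6), via lithium enolate 8 (not isolated)
Conditions: LiN(iPr)2 (1.1 equiv), THF, −78 °C; MeI, −78 to −20 °C
Reagents that add atoms: iodomethane CI
Why: Kinetic enolate alkylation: the only ketone is now flanked by the far CH2, so alpha'-deprotonation and SN2 methylation take place there, the hindered silylene resists the amide base, and the configuration of the new CH(CH3) centre is irrelevant because it becomes sp2 in step 7.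

Step 7
Reactants: 9 6-methyl silylene enone
Product: 11 diene (4aR)-2,2-di-tert-butyl-5,5,6,8-tetramethyl-7-(triisopropylsilyloxy)-4a,5-dihydro-4H-benzo[d][1,3,2]dioxasiline, via lithium enolate 10 (not isolated)
Conditions: LiN(iPr)2 (1.2 equiv), THF/DMPU, −78 to −40 °C; iPr3SiOTf, −78 °C; Et3N-deactivated silica
Reagents that add atoms: triisopropylsilyl trifluoromethanesulfonate CC(C)[Si](C(C)C)(C(C)C)OS(=O)(=O)C(F)(F)F
Why: Carbonyl-directed kinetic alpha'-enolisation and O-silylation with a hard silyl triflate should give the tetrasubstituted silyl enol ether and thereby the 1,3-dioxygenated diene, while the gamma C–H at the stereocentre is not touched at low temperature.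

Step 8
Reactants: 12 ethyl (R)-3-hydroxy-3-phenylpropanoate
Product: 13 (R)-3-hydroxy-N-methoxy-N-methyl-3-phenylpropanamide
Conditions: MeNH(OMe)·HCl (1.5 equiv), iPrMgCl (4.5 equiv), THF, −20 to 0 °C
Reagents that add atoms: N,O-dimethylhydroxylamine hydrochloride CNOC.Cl
Why: Aminolysis of the ester by the chloromagnesium amide of N,O-dimethylhydroxylamine (Weinreb amide formation); the carbinol centre takes no part, and the magnesium alkoxide formed in the flask shields the beta-hydroxy ester from elimination.

Step 9
Reactants: 13 (R)-3-hydroxy-N-methoxy-N-methyl-3-phenylpropanamide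
Product: 14 (R)-N-methoxy-N-methyl-3-phenyl-3-(triethylsilyloxy)propanamide
Conditions: Et3SiCl (1.2 equiv), imidazole (1.2 equiv), CH2Cl2, 0 °C to rt
Reagents that add atoms: chlorotriethylsilane CC[Si](Cl)(CC)CC
Why: Standard silylation of a secondary alcohol; triethylsilyl withstands the Grignard reagent, the bromination and the heating of step 12, yet is the silicon group most easily cleaved by mild acid in step 13.

Step 10
Reactants: 14 (R)-N-methoxy-N-methyl-3-phenyl-3-(triethylsilyloxy)propanamide; 15 ethynylmagnesium bromide
Product: 17 (R)-5-phenyl-5-(triethylsilyloxy)pent-1-yn-3-one, via magnesium hemiaminal adduct 16 (not isolated)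
Conditions: THF, −78 to 0 °C; inverse quench into cold aq. NaHSO4
Reagents that add atoms: none
Why: Weinreb ketone synthesis: the chelated tetrahedral adduct prevents a second addition, and the acidic inverse quench keeps the liberated amine from adding to the ynone.

Step 11
Reactants: 17 (R)-5-phenyl-5-(triethylsilyloxy)pent-1-yn-3-one
Product: 18 (R)-1-bromo-5-phenyl-5-(triethylsilyloxy)pent-1-yn-3-one
Conditions: NBS (1.1 equiv), AgNO3 (10 mol %), acetone, rt, dark
Reagents that add atoms: N-bromosuccinimide O=C1CCC(=O)N1Br
Why: Silver-catalysed electrophilic bromination of a terminal alkyne through the silver acetylide, a neutral reaction that leaves the silyl ether and the carbinol centre alone.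

Step 12
Reactants: 11 diene; 18 (R)-1-bromo-5-phenyl-5-(triethylsilyloxy)pent-1-yn-3-one
Product: 19 bicyclo[2.2.2]octa-2,5-diene adduct (bridgeheads C–CH3 and C–O(silylene); bridges C(CH3)2–CH with the CH2O arm syn to the enol ether bridge, C(OSiiPr3)=C(CH3), and C(Br)=C(acyl) with Br next to the C–CH3 bridgehead)
Conditions: 11 (1 equiv), 18 (1.5 equiv), BHT (cat.), toluene (2 M), 70–75 °C, sealed base-washed tube
Reagents that add atoms: none
Why: Thermal normal-electron-demand Diels–Alder reaction, concerted but asynchronous: the methyl-bearing diene terminus, which lies next to the silyloxy carbon and is pushed by both oxygen donors, bonds ahead of the rest to the bromine-bearing beta carbon of the ynone, and the oxygen-bearing terminus bonds to the acyl-bearing alpha carbon. The closest known reaction type is the cycloaddition of 1,3-dioxygenated cyclohexa-1,3-dienes with alkynones and 3-halopropiolates. The one new ring, six-membered and made of the four diene carbons and the two alkyne carbons, closes suprafacially in the [4+2] mode and turns the cyclohexadiene into a bicyclo[2.2.2]octa-2,5-diene. Both bridgehead centres arise together and are controlled by the ring CH centre of 11: the alkyne should come in over the face that carries H, anti to the CH2O arm, so that the arm ends syn to the silyl enol ether bridge, and an alkyne raises no endo/exo question. Regioselectivity is secured by the matched polarisation of diene and ynone, and a non-polar solvent disfavours a zwitterion that could expel bromide. The C(CH3)2 carbon blocks aromatisation by tautomerism, and a bath temperature of at most 75 °C is meant to stay below the onset of Alder–Rickert extrusion of the C(CH3)2–CH bridge and of 1,5-hydrogen shift in the diene.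

Step 13
Reactants: 19 bicyclo[2.2.2]octa-2,5-diene adduct
Product: 20 beta-hydroxy ketone (19 with free benzylic OH)
Conditions: PPTS (20 mol %), MeOH/CH2Cl2 1:1, 0 °C
Reagents that add atoms: none
Why: Acid-catalysed methanolysis of the most labile silyl ether; the cyclic silylene and the hindered tetrasubstituted triisopropylsilyl enol ether should not be protonated by so weak an acid.

Step 14
Reactants: 20 beta-hydroxy ketone
Product: 21 dihydropyranone (O–C6 bond closed; silylene and silyl enol ether retained)
Conditions: K2CO3 (1.2 equiv), MeCN, 0 °C to rt, short contact time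
Reagents that add atoms: none
Why: Intramolecular oxa-Michael addition–elimination (6-endo-trig) at the beta-bromo enone; the benzylic C–O bond is not broken, so (R) is retained, the still silylated bridgehead oxygen rules out a Grob-type fragmentation towards alkyne and ketone, and this is the only basic step the pyranone meets.

Step 15
Reactants: 21 dihydropyranone
Product: 22 diol (free bridgehead OH and free CH2OH; silyl enol ether retained)
Conditions: HF·pyridine, excess pyridine, THF, 0 °C
Reagents that add atoms: none
Why: Fluoride cleavage of the cyclic dialkoxysilane, which is attacked far faster than the hindered triisopropylsilyl enol ether buried in the cage, under buffered conditions that leave the pyranone closed.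

Step 16
Reactants: 22 diol
Product: 23 target CNP0322161.2
Conditions: PhI(OAc)2 (1.1 equiv), CH2Cl2/(CF3)2CHOH 4:1, 4 Å molecular sieves, −20 to 0 °C
Reagents that add atoms: none
Why: Alpha-oxygenation of a silyl enol ether with trivalent iodine (umpolung of the enol carbon): iodine should bind the open face next to the pyranone bridge, and the CH2OH group, held over the opposite face, displaces iodobenzene in a 5-exo closure, so the C(CH3)(O) centre can only form with its oxygen syn to the C(CH3)2–CH bridge.

## Compound list

1 | 2-methyldimedone (2,5,5-trimethylcyclohexane-1,3-dione) | CC1C(=O)CC(C)(C)CC1=O | starting material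
2 | 3-(benzyloxy)-2,5,5-trimethylcyclohex-2-en-1-one | CC1=C(OCc2ccccc2)CC(C)(C)CC1=O | intermediate
3 | lithium alpha'-enolate of 2 | CC1=C(OCc2ccccc2)CC(C)(C)C=C1O[Li] | intermediate
4 | 1-(benzyloxy)-2,5,5-trimethyl-3-(trimethylsilyloxy)cyclohexa-1,3-diene | CC1=C(OCc2ccccc2)CC(C)(C)C=C1O[Si](C)(C)C | intermediate
5 | (6R)-3-(benzyloxy)-6-(hydroxymethyl)-2,5,5-trimethylcyclohex-2-en-1-one | CC1(C)[C@H](CO)C(=O)C(C)=C(OCc2ccccc2)C1 | intermediate
6 | (4R)-4-(hydroxymethyl)-2,5,5-trimethylcyclohexane-1,3-dione (drawn as the enol next to the arm) | CC1(C)[C@H](CO)C(O)=C(C)C(=O)C1 | intermediate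
7 | silylene enone: di-tert-butylsilylene joining the CH2O arm and the adjacent enol oxygen, ketone on the far side, (R) at the ring CH | CC1(C)[C@@H]2CO[Si](C(C)(C)C)(C(C)(C)C)OC2=C(C)C(=O)C1 | intermediate
8 | lithium alpha'-enolate of 7 | CC1(C)[C@@H]2CO[Si](C(C)(C)C)(C(C)(C)C)OC2=C(C)C(O[Li])=C1 | intermediate
9 | 6-methyl silylene enone (epimers at the new CH(CH3) centre) | CC1(C)[C@@H]2CO[Si](C(C)(C)C)(C(C)(C)C)OC2=C(C)C(=O)C1C | intermediate
10 | lithium alpha'-enolate of 9 | CC1(C)[C@@H]2CO[Si](C(C)(C)C)(C(C)(C)C)OC2=C(C)C(O[Li])=C1C | intermediate
11 | diene: 1-silyloxy (silylene-tethered) 3-triisopropylsilyloxy 2,4,5,5-tetramethylcyclohexa-1,3-diene, (R) at the ring CH | CC1(C)[C@@H]2CO[Si](C(C)(C)C)(C(C)(C)C)OC2=C(C)C(O[Si](C(C)C)(C(C)C)C(C)C)=C1C | intermediate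
12 | ethyl (R)-3-hydroxy-3-phenylpropanoate | CCOC(=O)C[C@@H](O)c1ccccc1 | starting material
13 | (R)-3-hydroxy-N-methoxy-N-methyl-3-phenylpropanamide | CON(C)C(=O)C[C@@H](O)c1ccccc1 | intermediate
14 | (R)-N-methoxy-N-methyl-3-phenyl-3-(triethylsilyloxy)propanamide | CON(C)C(=O)C[C@H](c1ccccc1)O[Si](CC)(CC)CC | intermediate
15 | ethynylmagnesium bromide | C#C[Mg]Br | starting material
16 | bromomagnesium hemiaminal (tetrahedral) adduct of 14 and 15 | C#CC(O[Mg]Br)(N(C)OC)C[C@H](c1ccccc1)O[Si](CC)(CC)CC | intermediate
17 | (R)-5-phenyl-5-(triethylsilyloxy)pent-1-yn-3-one | C#CC(=O)C[C@H](c1ccccc1)O[Si](CC)(CC)CC | intermediate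
18 | (R)-1-bromo-5-phenyl-5-(triethylsilyloxy)pent-1-yn-3-one | BrC#CC(=O)C[C@H](c1ccccc1)O[Si](CC)(CC)CC | intermediate
19 | bicyclo[2.2.2]octa-2,5-diene Diels–Alder adduct | CC1(C)[C@@H]3CO[Si](C(C)(C)C)(C(C)(C)C)O[C@]32C(C)=C(O[Si](C(C)C)(C(C)C)C(C)C)[C@@]1(C)C(Br)=C2C(=O)C[C@H](c1ccccc1)O[Si](CC)(CC)CC | intermediate
20 | beta-hydroxy ketone (19 without the triethylsilyl group) | CC1(C)[C@@H]3CO[Si](C(C)(C)C)(C(C)(C)C)O[C@]32C(C)=C(O[Si](C(C)C)(C(C)C)C(C)C)[C@@]1(C)C(Br)=C2C(=O)C[C@H](c1ccccc1)O | intermediate
21 | dihydropyranone with silylene and silyl enol ether in place | CC1(C)[C@@H]3CO[Si](C(C)(C)C)(C(C)(C)C)O[C@]32C(C)=C(O[Si](C(C)C)(C(C)C)C(C)C)[C@@]1(C)C1=C2C(=O)C[C@H](c2ccccc2)O1 | intermediate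
22 | diol: free bridgehead OH and CH2OH, silyl enol ether in place | CC1(C)[C@H](CO)[C@]2(O)C(C)=C(O[Si](C(C)C)(C(C)C)C(C)C)[C@@]1(C)C1=C2C(=O)C[C@H](c2ccccc2)O1 | intermediate
23 | CNP0322161.2 | CC1(C)[C@@H]2CO[C@]3(C)C(=O)[C@@]1(C)C1=C(C(=O)C[C@H](c4ccccc4)O1)[C@]23O | target

## Step count and risks

Total step count: 16. Longest linear sequence: 12 (steps 1–7, then 12–16).

**Step 12.** The cycloaddition must join a fully substituted diene terminus next to C(CH3)2 to a bromine-bearing carbon.
- It may be too slow below the temperature at which the adduct fragments by Alder–Rickert loss of the saturated bridge.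
- It may turn stepwise, with loss of bromide and net alkynylation.
- Facial selectivity may be eroded.

The fallback sets out from diene 11 and the terminal ynone 17, whose beta carbon carries H instead of Br and is less hindered. Cycloaddition in toluene at about 60 °C should give, with the same regiochemical and facial sense, the bromine-free bicyclooctadiene F1. PPTS in MeOH should free the benzylic alcohol to give the beta-hydroxy enone F2. Oxidative cyclisation with divalent palladium then installs the O–C6 bond without a leaving group and comes back to the route at 21. The conditions are PdCl2(MeCN)2 cat., CuCl, Na2HPO4, O2, DME, 50 °C, and the mechanism is anti-oxypalladation followed by syn beta-hydride elimination.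

**Step 16.** Departure of iodobenzene from the C(CH3) carbon next to the free carbinol may trigger a 1,2-shift of the ring CH carbon (semipinacol reorganisation of the cage). Alternatively, acetate may be transferred in place of the arm oxygen. The fallback sets out from 22 and replaces the polar trivalent-iodine pathway with anodic oxidation of the silyl enol ether. The conditions are a reticulated vitreous carbon anode, Pt cathode, Et4NOTs, 2,6-lutidine, MeOH/THF and constant current. The enol ether radical cation is trapped by the tethered alcohol, and a second electron transfer and loss of silicon give the ketone. This is a known way to build tetrahydrofurans with a fully substituted carbon. It comes back to the route directly at 23, and no compound outside the list is made (F0).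

**Step 3.** Hydrolysis of the silyl enol ether in the aqueous medium may outrun the aldol reaction. Facial discrimination may also be low for a ring enolate flanked by C(CH3)2. The fallback sets out from 2. Its lithium enolate 3 is treated with monomeric formaldehyde gas (THF, −78 °C) to give the racemic hydroxymethyl ketone F3. Kinetic resolution with Burkholderia cepacia lipase and vinyl acetate in tBuOMe is expected to acetylate the (S)-alcohol to the (S)-acetate F4. The (R)-alcohol is left unreacted and is separated on silica, so the fallback comes back to the route at 5.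

## Further compounds

F1 | step 12 | bromine-free Diels–Alder adduct of 11 and 17 | CC1(C)[C@@H]3CO[Si](C(C)(C)C)(C(C)(C)C)O[C@]32C(C)=C(O[Si](C(C)C)(C(C)C)C(C)C)[C@@]1(C)C=C2C(=O)C[C@H](c1ccccc1)O[Si](CC)(CC)CC
F2 | step 12 | beta-hydroxy enone (F1 without the triethylsilyl group) | CC1(C)[C@@H]3CO[Si](C(C)(C)C)(C(C)(C)C)O[C@]32C(C)=C(O[Si](C(C)C)(C(C)C)C(C)C)[C@@]1(C)C=C2C(=O)C[C@H](c1ccccc1)O
F0 | step 16 | none | none
F3 | step 3 | racemic 3-(benzyloxy)-6-(hydroxymethyl)-2,5,5-trimethylcyclohex-2-en-1-one | CC1(C)C(CO)C(=O)C(C)=C(OCc2ccccc2)C1
F4 | step 3 | [(1S)-4-(benzyloxy)-3,6,6-trimethyl-2-oxocyclohex-3-en-1-yl]methyl acetate | CC1(C)[C@@H](COC(C)=O)C(=O)C(C)=C(OCc2ccccc2)C1
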